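**Retrosynthetic overview** (disconnections listed in build-up order so the numbering runs upward)
1. No ring is formed. Both benzene rings are bought intact as 3-bromo-2-fluorobenzaldehyde (1) and 2,4-dibromophenol (2), which bring three of the five bromines.
2. Diaryl ether C–O bond (made first): SNAr of 2 on the CHO-activated C–F of 1 gives aldehyde 3.
3. Phenol C–OH from C–CHO: Baeyer–Villiger oxidation via formate 4 gives phenol 5. The CHO group serves first as SNAr activator and then as masked OH.
4. C4–Br and C6–Br (made last): OH-directed double bromination of 5 via monobromide 6 gives target 7.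

**Assumption:** the SMILES contains no stereocentre and the diaryl ether axis rotates freely. The target is therefore achiral, and "single enantiomer" calls for no stereocontrol, only for the correct regioisomer.

Step 1
Reactants: 1 3-bromo-2-fluorobenzaldehyde; 2 2,4-dibromophenol
Product: 3 3-bromo-2-(2,4-dibromophenoxy)benzaldehyde
Conditions: K2CO3 (1.5 equiv), DMAc, 120 °C, 16 h
Reagents that add atoms: none
Why: This is an SNAr (addition–elimination) in which the ortho formyl group stabilises the Meisenheimer adduct and fluoride is by far the best leaving group, so deprotonated 2 displaces only F, the unactivated C–Br bonds stay intact, and no stereocentre is formed.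

Step 2
Reactants: 3 3-bromo-2-(2,4-dibromophenoxy)benzaldehyde
Product: 5 3-bromo-2-(2,4-dibromophenoxy)phenol, via aryl formate 4 (not isolated)
Conditions: mCPBA (1.5 equiv), CH2Cl2, 0 → 40 °C, 16 h; aqueous wash, solvent swap; cat. K2CO3 (0.2 equiv), MeOH, rt, 30 min
Reagents that add atoms: mCPBA (3-chloroperoxybenzoic acid), OOC(=O)c1cccc(Cl)c1
Why: This is a Baeyer–Villiger oxidation with a Dakin-type outcome, in which the aryl group bearing the ortho aryloxy donor migrates in preference to H to give the labile formate 4, which mild catalytic base in MeOH transesterifies to phenol 5 without touching C–Br or the ether and without forming a stereocentre.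

Step 3
Reactants: 5 3-bromo-2-(2,4-dibromophenoxy)phenol
Product: 7 3,4,6-tribromo-2-(2,4-dibromophenoxy)phenol, via 4-monobromide 6 (not isolated)
Conditions: Br2 (2.1 equiv), AcOH, rt, 3 h
Reagents that add atoms: bromine, BrBr
Why: This is an electrophilic aromatic bromination in which the free OH is the strongest donor and its only open para and ortho sites are C4 and C6, while C5 (meta to OH, finally between two Br) and the doubly deactivated ring B do not compete with two equivalents of Br2 at rt, and no stereocentre is formed.

**Compound list**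
1 | 3-bromo-2-fluorobenzaldehyde | O=Cc1cccc(Br)c1F | starting material
2 | 2,4-dibromophenol | Oc1ccc(Br)cc1Br | starting material
3 | 3-bromo-2-(2,4-dibromophenoxy)benzaldehyde | O=Cc1cccc(Br)c1Oc1ccc(Br)cc1Br | intermediate
4 | 3-bromo-2-(2,4-dibromophenoxy)phenyl formate | O=COc1cccc(Br)c1Oc1ccc(Br)cc1Br | intermediate
5 | 3-bromo-2-(2,4-dibromophenoxy)phenol | Oc1cccc(Br)c1Oc1ccc(Br)cc1Br | intermediate
6 | 3,4-dibromo-2-(2,4-dibromophenoxy)phenol | Oc1ccc(Br)c(Br)c1Oc1ccc(Br)cc1Br | intermediate
7 | 3,4,6-tribromo-2-(2,4-dibromophenoxy)phenol | Oc1c(Br)cc(Br)c(Br)c1Oc1ccc(Br)cc1Br | target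

**Total step count:** 3. **Longest linear sequence:** 3.

**Steps most likely to fail, in order of risk**

**Risk 1 is step 2.** The hindered, bromine-deactivated aldehyde may oxidise slowly or by H-migration to the benzoic acid. Stronger base in the cleavage could also invite a Smiles-type aryl shift between the two oxygens.

The fallback does not create the phenol oxygen by oxidation. It brings the oxygen in as a methyl ether and reverses the polarity of ring A. It sets out from 2 and comes back at 5, replacing steps 1 and 2.
- Purchased 1-bromo-2-iodo-3-methoxybenzene (COc1cccc(Br)c1I) is oxidised with mCPBA and TsOH·H2O in MeCN at 77 °C to 1-bromo-2-[hydroxy(tosyloxy)-λ3-iodanyl]-3-methoxybenzene F1.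
- This is trapped in the same pot with 1,3,5-trimethoxybenzene as (2-bromo-6-methoxyphenyl)(2,4,6-trimethoxyphenyl)iodonium tosylate F2.
- Compound 2 is then O-arylated without metal (K2CO3, MeCN, 60 °C). In this ligand coupling the electron-rich trimethoxyphenyl group stays on iodine and no C–Br bond is at risk. The product is 1-bromo-2-(2,4-dibromophenoxy)-3-methoxybenzene F3.
- BBr3 in CH2Cl2 (−78 °C to rt) cleaves the methyl ether through [3-bromo-2-(2,4-dibromophenoxy)phenoxy]dibromoborane F4, and aqueous work-up gives 5.

**Risk 2 is step 1.** A weakly nucleophilic, ortho-substituted phenoxide must attack a C–F flanked by CHO and Br. The aldehyde is only a moderate activator and suffers on long heating.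

The fallback replaces the formyl activator by nitro and reaches the OH through nitrogen. It sets out from 2 and comes back at 5, replacing steps 1 and 2.
- Compound 2 reacts with purchased 1-bromo-2-fluoro-3-nitrobenzene ([O-][N+](=O)c1cccc(Br)c1F) under K2CO3 in DMF at 60 °C to give 1-bromo-2-(2,4-dibromophenoxy)-3-nitrobenzene F5.
- Fe and NH4Cl in aqueous EtOH, which cause no hydrodebromination, give 3-bromo-2-(2,4-dibromophenoxy)aniline F6.
- NaNO2 in aqueous H2SO4 at 0 °C gives 3-bromo-2-(2,4-dibromophenoxy)benzenediazonium hydrogen sulfate F7.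
- Hydroxydediazoniation with Cu2O and a large excess of Cu(NO3)2 in water at rt gives 5. The excess Cu(II) intercepts the aryl radical before Pschorr-type closure to a dibenzofuran.

**Risk 3 is step 3.** Excess bromine could over-brominate C5 or C6′, or form a bromodienone, and a penta/hexabromide mixture is hard to separate.

The fallback lets NH2 rather than OH direct the two brominations and introduces the OH last, so no free phenol ever meets bromine. It sets out from 2 and comes back at 7.
- Compound 2 is taken through F5 to the aniline F6 exactly as in the preceding fallback.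
- NBS (2.05 equiv, MeCN, 0 °C) brominates only the para and ortho positions of the far more activated aniline ring, giving 3,4,6-tribromo-2-(2,4-dibromophenoxy)aniline F8.
- Nitrosylsulfuric acid (NaNO2, conc. H2SO4/AcOH, 0–10 °C) converts this weakly basic amine into 3,4,6-tribromo-2-(2,4-dibromophenoxy)benzenediazonium hydrogen sulfate F9.
- Cu2O and excess Cu(NO3)2 in water at rt give 7.

**Further compounds**
F1 | step 2 | 1-bromo-2-[hydroxy(tosyloxy)-λ3-iodanyl]-3-methoxybenzene | COc1cccc(Br)c1I(O)OS(=O)(=O)c1ccc(C)cc1
F2 | step 2 | (2-bromo-6-methoxyphenyl)(2,4,6-trimethoxyphenyl)iodonium tosylate | COc1cccc(Br)c1[I+]c1c(OC)cc(OC)cc1OC.Cc1ccc(cc1)S(=O)(=O)[O-]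
F3 | step 2 | 1-bromo-2-(2,4-dibromophenoxy)-3-methoxybenzene | COc1cccc(Br)c1Oc1ccc(Br)cc1Br
F4 | step 2 | [3-bromo-2-(2,4-dibromophenoxy)phenoxy]dibromoborane | BrB(Br)Oc1cccc(Br)c1Oc1ccc(Br)cc1Br
F5 | step 1 | 1-bromo-2-(2,4-dibromophenoxy)-3-nitrobenzene | [O-][N+](=O)c1cccc(Br)c1Oc1ccc(Br)cc1Br
F6 | step 1 | 3-bromo-2-(2,4-dibromophenoxy)aniline | Nc1cccc(Br)c1Oc1ccc(Br)cc1Br
F7 | step 1 | 3-bromo-2-(2,4-dibromophenoxy)benzenediazonium hydrogen sulfate | N#[N+]c1cccc(Br)c1Oc1ccc(Br)cc1Br.OS(=O)(=O)[O-]
F8 | step 3 | 3,4,6-tribromo-2-(2,4-dibromophenoxy)aniline | Nc1c(Br)cc(Br)c(Br)c1Oc1ccc(Br)cc1Br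
F9 | step 3 | 3,4,6-tribromo-2-(2,4-dibromophenoxy)benzenediazonium hydrogen sulfate | N#[N+]c1c(Br)cc(Br)c(Br)c1Oc1ccc(Br)cc1Br.OS(=O)(=O)[O-]
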